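**Retrosynthetic overview**

1. Feature: the seven-membered hydroxytropone ring consists of C2 and C3 of a 1,4-dioxygenated naphthalene (C2 is also furan C4 and lies in three rings; C3 carries the C–OH carbon and neighbours the C4 ketone), the two carbonyl and two ring-fusion carbons of an ortho-phthaloyl unit, and furan C3. This is a 2-substituted indane-1,3-dione whose C1–C2 bond has been opened by a 2,3-naphthalyne.
2. Furan last: the O1–C2 bond of the furan comes from oxidative closure of the naphthalene C1 oxygen onto C1' of a dienyl side chain; the dienyl hydroquinone is the prototropic isomer of a prenyl quinone, which comes from a 1,4-dimethoxynaphthalene by oxidative demethylation.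
3. Seven-membered ring: the naphthalene C2–CH(prenyl) and C3–C(=O) bonds come from σ-insertion of 1,4-dimethoxy-2,3-naphthalyne into 2-prenylindane-1,3-dione, which enlarges the five-membered ring by two carbons.
4. The ortho-silyl triflate comes from 1,4-dimethoxynaphthalene by ortho-lithiation/hydroxylation and carbamate-directed silylation, which avoids ortho-bromoaryllithium species that would eliminate to the aryne too early. The dione comes from indane-1,3-dione and prenyl bromide.
5. Ring order: naphthalene and both benzo rings are bought; the seven-membered ring forms in step 6 and the furan in step 9.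

Key step: step 6

Assumption: radermachol is one tautomeric system, so the naphthol–ketone form delivered by step 9 and the hydroxytropone form of the target SMILES are the same compound (shift of the chelated proton). Locants C1–C4 refer to the 1,4-dioxygenated naphthalene ring with C1 bearing the later furan oxygen, and C1'–C4' to the prenyl chain.

**Route**

Step 1
Reactants: 1 1,4-dimethoxynaphthalene
Product: 4 1,4-dimethoxynaphthalen-2-ol, via aryllithium 2 (not isolated), via boronate ester 3 (not isolated)
Conditions: n-BuLi, TMEDA, THF, 0 °C to rt; B(OMe)3, −78 °C to rt; AcOH, 30% H2O2, 0 °C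
Reagents that add atoms: hydrogen peroxide, OO
Why: Directed ortho-metalation beside a methoxy group (C2 and C3 are equivalent and are the only ortho sites), borylation and oxidative 1,2-aryl migration of the boronate should place the hydroxyl exactly where the C–Li bond stood, the acidic peroxide step sparing the electron-rich naphthol from base-promoted air oxidation.

Step 2
Reactants: 4 1,4-dimethoxynaphthalen-2-ol
Product: 5 1,4-dimethoxynaphthalen-2-yl N-isopropylcarbamate
Conditions: i-PrNCO, Et3N (cat.), CH2Cl2, rt
Reagents that add atoms: isopropyl isocyanate, CC(C)N=C=O
Why: Amine-catalysed addition of the naphthol O–H across the isocyanate gives the carbamate, which is the directing group for the next metalation and can later be removed under base alone.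

Step 3
Reactants: 5 1,4-dimethoxynaphthalen-2-yl N-isopropylcarbamate
Product: 9 1,4-dimethoxy-3-(trimethylsilyl)naphthalen-2-yl N-isopropylcarbamate, via N-silyl carbamate 6 (not isolated), via lithiated carbamate 7 (not isolated), via bis-silyl carbamate 8 (not isolated)
Conditions: TMSOTf, TMEDA, Et2O, 0 °C to rt; n-BuLi, TMEDA, −78 °C; TMSCl, −78 °C to rt; aq NaHSO4
Reagents that add atoms: chlorotrimethylsilane, C[Si](C)(C)Cl
Why: Carbamate-directed ortho-metalation after temporary N-silylation of the N–H: C3 is the only free ortho position and lies between the carbamate and the C4 methoxy group, so lithiation and C-silylation should occur there, and the labile N–Si bond is hydrolysed on work-up.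

Step 4
Reactants: 9 1,4-dimethoxy-3-(trimethylsilyl)naphthalen-2-yl N-isopropylcarbamate
Product: 11 1,4-dimethoxy-3-(trimethylsilyl)naphthalen-2-yl trifluoromethanesulfonate, via silyl naphthol 10 (not isolated)
Conditions: DBU, Et2NH, MeCN, 40 °C; PhNTf2, rt
Reagents that add atoms: N-phenylbis(trifluoromethanesulfonimide), O=S(=O)(N(c1ccccc1)S(=O)(=O)C(F)(F)F)C(F)(F)F
Why: DBU removes the carbamate N–H and the naphtholate is expelled (E1cB), diethylamine captures the isocyanate as a urea, and the naphtholate is triflated in the same flask, so the acid-sensitive aryl–silicon bond on this electron-rich ring never meets acid.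

Step 5
Reactants: 12 indane-1,3-dione; 13 1-bromo-3-methylbut-2-ene
Product: 14 2-(3-methylbut-2-enyl)indane-1,3-dione
Conditions: K2CO3, MeCN, 0 °C to rt, 12 in excess (2.5 equiv)
Reagents that add atoms: none
Why: SN2 C-alkylation of the stabilised dione enolate by the soft allylic bromide; the excess of dione should hold back the second alkylation, and the neutral 2,2-diprenyl by-product is removed because only the monoalkyl dione is extracted into aqueous carbonate.

Step 6
Reactants: 11 1,4-dimethoxy-3-(trimethylsilyl)naphthalen-2-yl trifluoromethanesulfonate; 14 2-(3-methylbut-2-enyl)indane-1,3-dione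
Product: 17 (±)-prenyl dimethoxy diketone (1,4-dimethoxynaphthalene whose C2 carries the CH(prenyl) end and C3 the ketone end of a CH(prenyl)–CO–ortho-C6H4–CO bridge), via naphthalyne 15 (not isolated), via cyclobutenoxide 16 (not isolated)
Conditions: CsF (3 equiv), MeCN, Ar, 14 (1.5 equiv) stirred with CsF at rt, then 11, 70 °C
Reagents that add atoms: none
Why: Fluoride removes the silyl group of 11 and triflate leaves to give the mirror-symmetric naphthalyne 15; the cesium enolate of 14 adds through C2 to one aryne carbon, the resulting ortho-aryl anion attacks the adjacent ring carbonyl, and the fused benzocyclobutenoxide 16 fragments by cleaving the old C1–C2 bond of the dione to a ketone-stabilised benzylic carbanion, which is protonated. The closest known reaction type is the aryne acyl-alkylation (σ-bond insertion into β-dicarbonyl compounds), which with cyclic 1,3-diketones enlarges the ring by two carbons. The four-membered ring of 16 closes 4-exo-trig, and the seven-membered ring is not closed by a cyclisation but arises when the bond shared by the four- and five-membered rings breaks. The one new stereocentre, the CH(prenyl) carbon, is set without control by protonation and is racemic, which is harmless because it becomes sp2 in step 8. No regiochemical question arises because both aryne carbons and both dione carbonyls are equivalent; C- over O-arylation follows from the soft delocalised carbon nucleophile, and insertion over plain α-arylation is favoured by deprotonating 14 fully before 11 is added, so that no acidic C–H remains to quench the aryl anion, which has the carbonyl at four-ring distance.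

Step 7
Reactants: 17 (±)-prenyl dimethoxy diketone
Product: 18 (±)-prenyl quinone (the same CH(prenyl)–CO–ortho-C6H4–CO bridge across C2 and C3 of 1,4-naphthoquinone)
Conditions: (NH4)2Ce(NO3)6 (2.2 equiv), MeCN–H2O, 0 °C
Reagents that add atoms: water, O
Why: Oxidative demethylation of the para-dimethoxyarene by tetravalent cerium: the arene radical cation is attacked by water at the methoxy-bearing carbons and methanol is lost, under conditions that prenyl side chains and aryl ketones tolerate in prenylnaphthoquinone syntheses when the oxidant is kept near stoichiometric and cold.

Step 8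
Reactants: 18 (±)-prenyl quinone
Product: 19 dienyl hydroquinone (naphthalene-1,4-diol whose C2 and C3 are bridged by C(=CH–CH=CMe2)–CO–ortho-C6H4–CO)
Conditions: Et3N (2 equiv), degassed THF, Ar, rt to 40 °C; aq NH4Cl
Reagents that add atoms: none
Why: Base-mediated prototropic isomerisation of an alkyl quinone through its ortho-quinone methide to the ortho-alkenyl hydroquinone: the methine, acidified by the aryl ketone and vinylogously by the C4 quinone carbonyl, is deprotonated, the extended enolate is protonated on oxygen and a second proton leaves the allylic C1' methylene, and aromatisation of the strongly oxidising acyl quinone ring should make the conjugated diene-hydroquinone the thermodynamic tautomer.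

Step 9
Reactants: 19 dienyl hydroquinone
Product: 21 radermachol, via iodo dihydrofuran 20 (not isolated)
Conditions: I2 (1.1 equiv), K2CO3, THF, Ar, dark, 0 °C to rt
Reagents that add atoms: none
Why: Iodine-mediated oxidative cyclisation of an ortho-(1-alkenyl)phenol to a benzofuran, the reaction that converts 2-hydroxystilbenes into 2-arylbenzofurans: the C1 naphtholate closes onto iodine-activated C1' (five-membered ring, preferred over the seven-membered ether that attack at the dimethyl-bearing terminus would give), carbonate eliminates HI from iodide 20, and the furan aromatises with the chelated proton resting as in the hydroxytropone form of radermachol.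

**Compound list**

1 | 1,4-dimethoxynaphthalene | COc1ccc(OC)c2ccccc12 | starting material
2 | (1,4-dimethoxynaphthalen-2-yl)lithium, formed in the flask | [Li]c1cc(OC)c2ccccc2c1OC | intermediate
3 | dimethyl (1,4-dimethoxynaphthalen-2-yl)boronate, formed in the flask | COB(OC)c1cc(OC)c2ccccc2c1OC | intermediate
4 | 1,4-dimethoxynaphthalen-2-ol | COc1cc(O)c(OC)c2ccccc12 | intermediate
5 | 1,4-dimethoxynaphthalen-2-yl N-isopropylcarbamate | COc1cc(OC(=O)NC(C)C)c(OC)c2ccccc12 | intermediate
6 | 1,4-dimethoxynaphthalen-2-yl N-isopropyl-N-(trimethylsilyl)carbamate, formed in the flask | COc1cc(OC(=O)N(C(C)C)[Si](C)(C)C)c(OC)c2ccccc12 | intermediate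
7 | 3-lithio-1,4-dimethoxynaphthalen-2-yl N-isopropyl-N-(trimethylsilyl)carbamate, formed in the flask | COc1c([Li])c(OC(=O)N(C(C)C)[Si](C)(C)C)c(OC)c2ccccc12 | intermediate
8 | 1,4-dimethoxy-3-(trimethylsilyl)naphthalen-2-yl N-isopropyl-N-(trimethylsilyl)carbamate, formed in the flask | COc1c([Si](C)(C)C)c(OC(=O)N(C(C)C)[Si](C)(C)C)c(OC)c2ccccc12 | intermediate
9 | 1,4-dimethoxy-3-(trimethylsilyl)naphthalen-2-yl N-isopropylcarbamate | COc1c([Si](C)(C)C)c(OC(=O)NC(C)C)c(OC)c2ccccc12 | intermediate
10 | 1,4-dimethoxy-3-(trimethylsilyl)naphthalen-2-ol, present in the flask as its DBU-H naphtholate | COc1c([Si](C)(C)C)c(O)c(OC)c2ccccc12 | intermediate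
11 | 1,4-dimethoxy-3-(trimethylsilyl)naphthalen-2-yl trifluoromethanesulfonate | COc1c2ccccc2c(OC)c([Si](C)(C)C)c1OS(=O)(=O)C(F)(F)F | intermediate
12 | indane-1,3-dione | O=C1CC(=O)c2ccccc12 | starting material
13 | 1-bromo-3-methylbut-2-ene (prenyl bromide) | CC(C)=CCBr | starting material
14 | 2-(3-methylbut-2-enyl)indane-1,3-dione | CC(C)=CCC1C(=O)c2ccccc2C1=O | intermediate
15 | 1,4-dimethoxy-2,3-didehydronaphthalene (naphthalyne), formed in the flask | COC1=C2C=CC=CC2=C(OC)C#C1 | intermediate
16 | cesium alkoxide of the benzocyclobutenol fused to the indanone (racemic), formed in the flask | [Cs+].COc1c2ccccc2c(OC)c2c1C1(CC=C(C)C)C(=O)c3ccccc3C21[O-] | intermediate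
17 | (±)-prenyl dimethoxy diketone: 1,4-dimethoxynaphthalene with C2 and C3 bridged by CH(prenyl)–CO–ortho-C6H4–CO, CH on C2 | COc1c2ccccc2c(OC)c2c1C(CC=C(C)C)C(=O)c1ccccc1C2=O | intermediate
18 | (±)-prenyl quinone: 1,4-naphthoquinone with the same bridge across C2 and C3 | CC(C)=CCC1C(=O)c2ccccc2C(=O)C2=C1C(=O)c1ccccc1C2=O | intermediate
19 | dienyl hydroquinone: naphthalene-1,4-diol with C2 and C3 bridged by C(=CH–CH=CMe2)–CO–ortho-C6H4–CO, alkene geometry not controlled | CC(C)=CC=C1C(=O)c2ccccc2C(=O)c2c(O)c3ccccc3c(O)c21 | intermediate
20 | 3-iodo-2-(2-methylprop-1-enyl)-2,3-dihydrofuran fused to the naphthol (racemic, relative configuration not controlled), formed in the flask | CC(C)=CC1Oc2c3ccccc3c(O)c3c2C1(I)C(=O)c1ccccc1C3=O | intermediate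
21 | radermachol | CC(C)=Cc1oc2c3c(c(O)c4ccccc4c(=O)c13)C(=O)c1ccccc1-2 | target

**Step count and risks**

Total step count: 9. Longest linear sequence: 8 steps (steps 1–4, then 6–9).

Steps most likely to fail:

Step 6. The ortho-aryl anion may be protonated before it reaches the carbonyl, which would stop at plain α-arylation of the hindered tertiary enolate. Carbon–carbon bond formation at an aryne carbon flanked by a methoxy group may also be slow enough for the aryne to be consumed otherwise, and the acidic product may be arylated again. The fallback sets out from 11 and 12 and returns at 17. The naphthalyne from 11 is inserted under the same fluoride conditions into unsubstituted indane-1,3-dione 12, whose secondary nucleophilic carbon is the best-established substrate type for this ring expansion, to give the methylene diketone F1. Its CH2 group, flanked by the aryl ketone and the naphthalene, is then mono-C-prenylated with 13 (K2CO3, acetone) to reach 17, so the alkyl group is introduced after the ring expansion.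

Step 8. The proton shifts may stop at the enol or quinone methide stage, or the quinone methide may be lost through intermolecular Michael addition or adventitious air oxidation of the anion. The fallback sets out from 17 and returns at 19, creating the C=C1' double bond by enolate chemistry before the quinone is unveiled. Enolisation of 17 with LiN(SiMe3)2 (THF, −78 °C) and bromination with NBS should give the tertiary α-bromo ketone F2. DBU eliminates HBr toward the only β-hydrogens (C1') to give the dienone dimethyl ether F3. (NH4)2Ce(NO3)6 in aqueous MeCN gives the alkenyl quinone F4, and aqueous Na2S2O4 reduces the quinone to the hydroquinone 19.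

Step 9. Iodine may oxidise the hydroquinone to the alkenyl quinone faster than the ring closes, may add to the terminal trisubstituted alkene, or closure may take place at the far diene terminus. The fallback sets out from 19 and returns at 21, separating ring closure from oxidation. Catalytic p-TsOH in CH2Cl2 should protonate the dienone and let the C1 hydroxyl close onto the allyl-cation-like C1' to give the 2-(2-methylprop-1-enyl)-2,3-dihydrofuran F5 (racemic, cis/trans mixture). DDQ in dioxane with warming then dehydrogenates the dihydrofuran, whose C3–H is doubly activated, to the furan 21.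

**Further compounds**

F1 | step 6 | methylene diketone: 1,4-dimethoxynaphthalene with C2 and C3 bridged by CH2–CO–ortho-C6H4–CO | COc1c2ccccc2c(OC)c2c1CC(=O)c1ccccc1C2=O
F2 | step 8 | (±)-α-bromo ketone: 17 with Br in place of H on the prenyl-bearing carbon | COc1c2ccccc2c(OC)c2c1C(Br)(CC=C(C)C)C(=O)c1ccccc1C2=O
F3 | step 8 | dienone dimethyl ether: 1,4-dimethoxynaphthalene with C2 and C3 bridged by C(=CH–CH=CMe2)–CO–ortho-C6H4–CO | COc1c2ccccc2c(OC)c2c1C(=CC=C(C)C)C(=O)c1ccccc1C2=O
F4 | step 8 | alkenyl quinone: 1,4-naphthoquinone with the same dienylidene bridge | CC(C)=CC=C1C(=O)c2ccccc2C(=O)C2=C1C(=O)c1ccccc1C2=O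
F5 | step 9 | (±)-2-(2-methylprop-1-enyl)-2,3-dihydrofuran fused to the naphthol (2,3-dihydroradermachol, cis/trans mixture) | CC(C)=CC1Oc2c3ccccc3c(O)c3c2C1C(=O)c1ccccc1C3=O
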